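**Retrosynthetic overview**

1. The target is traced back (desilylation, Steglich esterification with stearic acid, MnO2 oxidation) to a triol that holds the enal as its (Z)-allylic alcohol. The strategic cut is the C(sp3)–C(sp2) bond between the allylic CH2 ending the two-carbon arm on the quaternary ring carbon and the vinylic CH of the side chain.
2. Both carbons are electrophilic in their precursors: the CH2 is the anomeric carbon (aldehyde level) of a five-membered lactol, the CH an (E)-vinyl iodide. They are joined by polarity reversal: the lactol reacts as its N–H hydrazone (alkyl carbanion equivalent) under zerovalent nickel with loss of N2.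
3. Enabling feature: in the target the tertiary hydroxyl on ring carbon C-5 and the CH2CH2 arm on the neighbouring quaternary carbon C-6 are cis. O(C-5), the arm's terminal carbon, the arm's inner CH2, C-6 and C-5 therefore close a cis-fused oxolane (γ-lactone, then lactol) ring on the cyclohexane; it stores the coupling carbon as a masked aldehyde and is opened in the key step, freeing the C-5 hydroxyl.
4. Ring fragment from (R)-carvone, whose cyclohexane (ring A) is present from the start. α′-Allylation, methyl addition with oxidative transposition, Luche reduction and Eschenmoser–Claisen rearrangement set C-1 and the quaternary C-6. Iodolactonisation closes the temporary lactone (ring B, the only ring formed) and sets C-5. The isopropenyl group becomes the (Z)-enal by SeO2 oxidation and hydride isomerisation.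
5. Side chain from propargyl alcohol (carboalumination/iodination), geranyl chloride (α-selective barium addition) and a CBS reduction for the (R)-carbinol.

Key step: step 19

Assumption: (R)-(−)-carvone, propargyl alcohol, geranyl chloride and stearic acid are bought; kinetic allylation of the carvone enolate is taken to go trans to the isopropenyl group; locants C-1 to C-6 in the Why lines are those of the target ring (C-1 = CH with the three-carbon chain, C-2 = enal-bearing carbon, C-5 = carbinol carbon, C-6 = quaternary carbon).

**Route**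

Step 1
Reactants: 1 (R)-(−)-carvone
Product: 3 (5R,6S)-2-methyl-5-(prop-1-en-2-yl)-6-(prop-2-en-1-yl)cyclohex-2-en-1-one, via lithium dienolate 2 (not isolated)
Conditions: LiN(i-Pr)2, THF, −78 °C; then allyl bromide, DMPU, −78 to −30 °C
Reagents that add atoms: allyl bromide, C=CCBr
Why: Kinetic enolate alkylation: deprotonation at the α′-CH2 gives the cross-conjugated dienolate 2, and allyl bromide should approach the face opposite the neighbouring isopropenyl group, which sets the new centre (future C-1) trans to it.

Step 2
Reactants: 3 (5R,6S)-6-allylcarvone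
Product: 4 (5R,6S)-1,2-dimethyl-5-(prop-1-en-2-yl)-6-(prop-2-en-1-yl)cyclohex-2-en-1-ol (mixture of C-1 carbinol epimers)
Conditions: MeLi, Et2O, −78 °C; H2O
Reagents that add atoms: methyllithium, [Li]C
Why: 1,2-Addition of an organolithium to the enone carbonyl installs the future C-6 methyl group, and the configuration of the new carbinol does not matter because this carbon becomes sp2 in step 3.

Step 3
Reactants: 4 tertiary allylic alcohol
Product: 5 (4S,5R)-2,3-dimethyl-5-(prop-1-en-2-yl)-4-(prop-2-en-1-yl)cyclohex-2-en-1-one
Conditions: pyridinium chlorochromate [C5H5NH][CrO3Cl], 4 Å MS, CH2Cl2, rt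
Reagents that add atoms: pyridinium chlorochromate, [O-][Cr](=O)(=O)Cl.c1cc[nH+]cc1
Why: Babler–Dauben oxidative transposition: the tertiary allylic chromate ester undergoes a [3,3] shift and is oxidised to the transposed enone, which leaves both methyl groups on the tetrasubstituted alkene and creates no stereocentre.

Step 4
Reactants: 5 transposed enone
Product: 6 (1S,4S,5R)-2,3-dimethyl-5-(prop-1-en-2-yl)-4-(prop-2-en-1-yl)cyclohex-2-en-1-ol
Conditions: NaBH4, CeCl3·7H2O, MeOH, −78 °C
Reagents that add atoms: none
Why: Luche reduction gives only 1,2-reduction, and hydride should add anti to the isopropenyl group two carbons away (the course that turns carvone into cis-carveol), which sets the carbinol (1S) cis to isopropenyl and therefore trans to the allyl group.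

Step 5
Reactants: 6 allylic alcohol
Product: 8 N,N-dimethyl-2-[(1R,5R,6S)-1,2-dimethyl-5-(prop-1-en-2-yl)-6-(prop-2-en-1-yl)cyclohex-2-en-1-yl]acetamide, via ketene N,O-acetal 7 (not isolated)
Conditions: MeC(OMe)2NMe2, xylene, 140 °C
Reagents that add atoms: N,N-dimethylacetamide dimethyl acetal, COC(C)(OC)N(C)C
Why: Eschenmoser–Claisen rearrangement: the ketene N,O-acetal 7 rearranges suprafacially, so the new C–C bond forms on the ring face that the C–O bond leaves, which is also the face opposite the adjacent allyl group, and this sets the quaternary centre C-6 with its acetamide arm trans to allyl and its methyl cis to it.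

Step 6
Reactants: 8 γ,δ-unsaturated amide
Product: 10 (3aR,4S,5R,7R,7aR)-7-iodo-3a,7a-dimethyl-5-(prop-1-en-2-yl)-4-(prop-2-en-1-yl)hexahydro-1-benzofuran-2(3H)-one (cis-fused lactone, iodide trans to the ring oxygen), via iminium lactone iodide 9 (not isolated)
Conditions: I2, THF/H2O, 0 °C to rt
Reagents that add atoms: iodine, II; water, O
Why: Iodolactonisation of a γ,δ-unsaturated amide: the amide oxygen on its two-atom tether can reach the tertiary alkene carbon only from its own face in a 5-exo closure, so the cis-fused γ-lactone forms with the new C-5–O bond cis to the arm and iodide anti to it, and the iminium ether 9 is hydrolysed by the water present.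

Step 7
Reactants: 10 iodolactone
Product: 11 (3aR,4S,5R,7aS)-3a,7a-dimethyl-5-(prop-1-en-2-yl)-4-(prop-2-en-1-yl)hexahydro-1-benzofuran-2(3H)-one
Conditions: Bu3SnH, AIBN (cat.), toluene, 80 °C
Reagents that add atoms: none
Why: Radical-chain dehalogenation removes the secondary iodide, whose radical has no favourable cyclisation onto either remote alkene, and no stereocentre changes.

Step 8
Reactants: 11 lactone
Product: 13 (3aR,4S,5R,7aS)-4-(3-hydroxypropyl)-3a,7a-dimethyl-5-(prop-1-en-2-yl)hexahydro-1-benzofuran-2(3H)-one, via catechol boronate 12 (not isolated)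
Conditions: catecholborane, RhCl(PPh3)3 (2 mol %), THF, rt; then H2O2, pH 7 phosphate buffer, EtOH, 0 °C
Reagents that add atoms: hydrogen peroxide, OO
Why: Rhodium-catalysed hydroboration with catecholborane is strongly selective for the monosubstituted terminal alkene over the 1,1-disubstituted isopropenyl group and places boron on the terminal carbon, and buffered peroxide oxidises boronate 12 to the primary alcohol without opening the lactone.

Step 9
Reactants: 13 hydroxypropyl lactone
Product: 14 3-[(3aR,4S,5R,7aS)-3a,7a-dimethyl-2-oxo-5-(prop-1-en-2-yl)octahydro-1-benzofuran-4-yl]propyl acetate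
Conditions: Ac2O, pyridine, DMAP (cat.), CH2Cl2, rt
Reagents that add atoms: acetic anhydride, CC(=O)OC(C)=O
Why: Acylation of the only hydroxyl group; the acetate keeps the primary alcohol out of the oxidation and hydrogen-transfer chemistry of steps 10 and 11 and is removed without an extra step in step 12.

Step 10
Reactants: 14 acetate
Product: 16 2-[(3aR,4S,5R,7aS)-4-(3-acetoxypropyl)-3a,7a-dimethyl-2-oxooctahydro-1-benzofuran-5-yl]prop-2-enal, via allylic alcohol 15 (not isolated)
Conditions: SeO2 (0.5 equiv), t-BuOOH, CH2Cl2, rt; then MnO2, CH2Cl2, rt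
Reagents that add atoms: selenium dioxide, O=[Se]=O; tert-butyl hydroperoxide, CC(C)(C)OO
Why: Allylic oxidation with SeO2 (ene reaction followed by a [2,3] shift) attacks the methyl group of the only alkene left, and MnO2 (allylic alcohol oxidation) takes alcohol 15 on to the 2-substituted acrolein.

Step 11
Reactants: 16 2-substituted acrolein
Product: 17 (2Z)-2-[(3aR,4S,7aS)-4-(3-acetoxypropyl)-3a,7a-dimethyl-2-oxohexahydro-1-benzofuran-5(4H)-ylidene]propanal
Conditions: RuHCl(CO)(PPh3)3 (5 mol %), toluene, 80 °C
Reagents that add atoms: none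
Why: Metal-hydride alkene isomerisation (hydrometalation at the terminal CH2, then β-hydride elimination of the ring methine hydrogen) moves the double bond to the tetrasubstituted conjugated position, and allylic 1,3-strain with the equatorial chain on C-1 should leave the small formyl group rather than the methyl group syn to C-1, which is the (Z)-geometry of the target.

Step 12
Reactants: 17 (Z)-enal lactone acetate
Product: 18 (3aR,4S,5Z,7aS)-4-(3-hydroxypropyl)-5-(1-hydroxypropan-2-ylidene)-3a,7a-dimethyloctahydro-1-benzofuran-2-ol (lactol, mixture of anomers)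
Conditions: i-Bu2AlH (4.5 equiv), CH2Cl2, −78 °C; aq. potassium sodium tartrate
Reagents that add atoms: none
Why: Hydride reduction with i-Bu2AlH at low temperature stops at the aluminium hemiacetal of the γ-lactone (lactol after work-up), reduces the enal 1,2 to the allylic alcohol and cleaves the acetate in the same operation, with no change at any stereocentre or alkene.

Step 13
Reactants: 19 propargyl alcohol
Product: 21 (E)-3-iodo-2-methylprop-2-en-1-ol, via alkenylalane 20 (not isolated)
Conditions: AlMe3, Cp2ZrCl2 (25 mol %), CH2Cl2, 0 °C to rt; then I2, THF, −30 °C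
Reagents that add atoms: trimethylaluminium, C[Al](C)C; iodine, II
Why: Zirconium-catalysed carboalumination adds methyl and aluminium syn across the alkyne with aluminium on the terminal carbon, and iodinolysis of alane 20 with retention gives the (E)-iodoalkene.

Step 14
Reactants: 21 (E)-3-iodo-2-methylprop-2-en-1-ol
Product: 22 (E)-3-iodo-2-methylprop-2-enal
Conditions: MnO2, CH2Cl2, rt
Reagents that add atoms: none
Why: Allylic alcohol oxidation with MnO2 gives the enal and leaves the vinyl iodide and its geometry untouched.

Step 15
Reactants: 22 (E)-3-iodo-2-methylprop-2-enal; 23 geranyl chloride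
Product: 25 (1E,5E)-1-iodo-2,6,10-trimethylundeca-1,5,9-trien-3-ol (racemic), via geranylbarium chloride 24 (not isolated)
Conditions: BaI2, lithium biphenylide (2 equiv), THF, rt; 23, −78 °C; then 22, −78 °C
Reagents that add atoms: none
Why: Allylic barium reagents add to aldehydes at the α-carbon with retention of the (E)-allyl geometry (α-selective carbonyl allylation), which gives the linear homoallylic alcohol by 1,2-addition; the carbinol forms as a racemate that steps 16 and 17 correct.

Step 16
Reactants: 25 racemic alcohol
Product: 26 (1E,5E)-1-iodo-2,6,10-trimethylundeca-1,5,9-trien-3-one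
Conditions: Dess–Martin periodinane, NaHCO3, CH2Cl2, 0 °C
Reagents that add atoms: none
Why: Dess–Martin oxidation under bicarbonate buffer gives the ketone without moving the skipped alkene into conjugation.

Step 17
Reactants: 26 β-iodo enone
Product: 27 (1E,3R,5E)-1-iodo-2,6,10-trimethylundeca-1,5,9-trien-3-ol
Conditions: (S)-2-methyl-CBS-oxazaborolidine (20 mol %), catecholborane, toluene, −78 °C
Reagents that add atoms: none
Why: Corey–Bakshi–Shibata reduction: with the iodoalkenyl group as the large and the CH2 group as the small substituent, the (S)-oxazaborolidine should direct hydride to the face that gives the (R)-alcohol, and catecholborane does not hydroborate the trisubstituted alkenes at this temperature.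

Step 18
Reactants: 27 (R)-allylic alcohol
Product: 28 tert-butyl{[(1E,3R,5E)-1-iodo-2,6,10-trimethylundeca-1,5,9-trien-3-yl]oxy}dimethylsilane
Conditions: t-BuMe2SiCl, imidazole, DMF, rt
Reagents that add atoms: tert-butyldimethylsilyl chloride, CC(C)(C)[Si](C)(C)Cl
Why: Silyl ether formation protects the secondary allylic alcohol against the base of step 19 and the oxidant of step 20.

Step 19
Reactants: 18 lactol; 28 (E)-vinyl iodide
Product: 30 (1S,2R,3S,4Z)-2-[(3E,5R,7E)-5-(tert-butyldimethylsilyloxy)-4,8,12-trimethyltrideca-3,7,11-trien-1-yl]-3-(3-hydroxypropyl)-4-(1-hydroxypropan-2-ylidene)-1,2-dimethylcyclohexan-1-ol, via hydrazone 29 (not isolated)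
Conditions: N2H4·H2O (1.2 equiv), THF, rt; then 28, Ni(cod)2 (10 mol %), PMe3 (20 mol %), DBU, THF, 50 °C
Reagents that add atoms: none
Why: Proposed new method: the lactol opens to its hydroxy aldehyde and condenses with hydrazine to the N–H hydrazone 29, zerovalent nickel adds oxidatively to the C–I bond of 28, the deprotonated hydrazone binds nickel through nitrogen, and loss of N2 from the diazene tautomer hands the former aldehyde carbon to nickel as an alkyl ligand (a Wolff–Kishner-type carbanion equivalent) that reductively eliminates with the alkenyl ligand, so two carbons that are both electrophilic in their precursors are joined by polarity reversal. The closest known reaction types are the nickel-catalysed cross-coupling of aldehyde N–H hydrazones with aryl halides and the ruthenium-catalysed additions of aliphatic aldehyde hydrazones as alkyl carbanion equivalents, and the step asks for their extension to an aliphatic hydrazone paired with an alkenyl iodide. No ring is closed, instead the temporary oxolane ring is opened, which removes the oxygen from the coupling carbon and frees the tertiary C-5 hydroxyl without a deprotection, and no stereocentre is formed. The step needs retention of the (E)-geometry of 28, which oxidative addition and reductive elimination at nickel should preserve, and C–C bond formation in preference to N-alkenylation, plain Wolff–Kishner protonation or β-hydride elimination, which a small electron-rich phosphine and the fast-eliminating alkenyl partner should favour. Chemoselectivity is secured by the substrate, because the lactol carbon is the only carbonyl-level carbon in either partner (the enal is held as its allylic alcohol and the ester is not yet in place), so hydrazine can engage that carbon alone.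

Step 20
Reactants: 30 coupled triol
Product: 31 (2Z)-2-[(2S,3R,4S)-3-[(3E,5R,7E)-5-(tert-butyldimethylsilyloxy)-4,8,12-trimethyltrideca-3,7,11-trien-1-yl]-4-hydroxy-2-(3-hydroxypropyl)-3,4-dimethylcyclohexylidene]propanal
Conditions: MnO2, CH2Cl2, rt
Reagents that add atoms: none
Why: Allylic alcohol oxidation with MnO2 is chemoselective here because the other allylic oxygen is silylated and saturated primary and tertiary alcohols do not react, so only the (Z)-enal is restored.

Step 21
Reactants: 31 enal diol; 32 stearic acid
Product: 33 silyl-protected stearate, 3-[(1S,2R,3S,6Z)-2-[(3E,5R,7E)-5-(tert-butyldimethylsilyloxy)-4,8,12-trimethyltrideca-3,7,11-trien-1-yl]-3-hydroxy-2,3-dimethyl-6-(1-oxopropan-2-ylidene)cyclohexyl]propyl octadecanoate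
Conditions: EDC·HCl, DMAP, CH2Cl2, rt
Reagents that add atoms: none
Why: Steglich esterification acylates the one unhindered hydroxyl, the primary alcohol, while the tertiary alcohol stays free.

Step 22
Reactants: 33 silyl-protected stearate
Product: 34 CNP0187319.2, 3-[(1S,2R,3S,6Z)-3-hydroxy-2-[(3E,5R,7E)-5-hydroxy-4,8,12-trimethyltrideca-3,7,11-trien-1-yl]-2,3-dimethyl-6-(1-oxopropan-2-ylidene)cyclohexyl]propyl octadecanoate
Conditions: HF·pyridine, pyridine, THF, 0 °C to rt
Reagents that add atoms: none
Why: Fluoride-mediated desilylation under pyridine buffering removes the secondary silyl ether and leaves the ester, the enal and the alkene geometries intact, giving the target.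

**Compound list**

1 | (R)-(−)-carvone | CC1=CC[C@H](CC1=O)C(C)=C | starting material
2 | lithium dienolate of carvone | [Li]OC1=C[C@H](C(C)=C)CC=C1C | intermediate
3 | (5R,6S)-6-allylcarvone | C=CC[C@H]1[C@H](C(C)=C)CC=C(C)C1=O | intermediate
4 | (5R,6S)-1,2-dimethyl-5-isopropenyl-6-allylcyclohex-2-en-1-ol (C-1 epimers) | C=CC[C@H]1[C@H](C(C)=C)CC=C(C)C1(C)O | intermediate
5 | (4S,5R)-2,3-dimethyl-5-isopropenyl-4-allylcyclohex-2-en-1-one | C=CC[C@H]1[C@H](C(C)=C)CC(=O)C(C)=C1C | intermediate
6 | (1S,4S,5R)-2,3-dimethyl-5-isopropenyl-4-allylcyclohex-2-en-1-ol | C=CC[C@H]1[C@H](C(C)=C)C[C@H](O)C(C)=C1C | intermediate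
7 | ketene N,O-acetal [1-(dimethylamino)vinyl ether] of 6 | C=CC[C@H]1[C@H](C(C)=C)C[C@H](OC(=C)N(C)C)C(C)=C1C | intermediate
8 | N,N-dimethyl-2-[(1R,5R,6S)-1,2-dimethyl-5-isopropenyl-6-allylcyclohex-2-en-1-yl]acetamide | C=CC[C@H]1[C@H](C(C)=C)CC=C(C)[C@]1(C)CC(=O)N(C)C | intermediate
9 | iminium lactone iodide (cyclic O-alkyl iminium from 8) | C=CC[C@H]1[C@H](C(C)=C)C[C@@H](I)[C@]2(C)OC(=[N+](C)C)C[C@]12C.[I-] | intermediate
10 | (3aR,4S,5R,7R,7aR)-7-iodo-3a,7a-dimethyl-5-isopropenyl-4-allylhexahydro-1-benzofuran-2(3H)-one | C=CC[C@H]1[C@H](C(C)=C)C[C@@H](I)[C@]2(C)OC(=O)C[C@]12C | intermediate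
11 | (3aR,4S,5R,7aS)-3a,7a-dimethyl-5-isopropenyl-4-allylhexahydro-1-benzofuran-2(3H)-one | C=CC[C@H]1[C@H](C(C)=C)CC[C@]2(C)OC(=O)C[C@]12C | intermediate
12 | B-alkyl catechol boronate of 11 | B1(CCC[C@H]2[C@H](C(C)=C)CC[C@]3(C)OC(=O)C[C@]23C)Oc2ccccc2O1 | intermediate
13 | (3aR,4S,5R,7aS)-4-(3-hydroxypropyl)-3a,7a-dimethyl-5-isopropenylhexahydro-1-benzofuran-2(3H)-one | OCCC[C@H]1[C@H](C(C)=C)CC[C@]2(C)OC(=O)C[C@]12C | intermediate
14 | acetate of 13 | CC(=O)OCCC[C@H]1[C@H](C(C)=C)CC[C@]2(C)OC(=O)C[C@]12C | intermediate
15 | allylic alcohol [5-(3-hydroxyprop-1-en-2-yl) analogue of 14] | CC(=O)OCCC[C@H]1[C@H](C(=C)CO)CC[C@]2(C)OC(=O)C[C@]12C | intermediate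
16 | 2-[(3aR,4S,5R,7aS)-4-(3-acetoxypropyl)-3a,7a-dimethyl-2-oxooctahydro-1-benzofuran-5-yl]prop-2-enal | CC(=O)OCCC[C@H]1[C@H](C(=C)C=O)CC[C@]2(C)OC(=O)C[C@]12C | intermediate
17 | (2Z)-2-[(3aR,4S,7aS)-4-(3-acetoxypropyl)-3a,7a-dimethyl-2-oxohexahydro-1-benzofuran-5(4H)-ylidene]propanal | CC(=O)OCCC[C@H]1/C(=C(/C)C=O)CC[C@]2(C)OC(=O)C[C@]12C | intermediate
18 | (3aR,4S,5Z,7aS)-4-(3-hydroxypropyl)-5-(1-hydroxypropan-2-ylidene)-3a,7a-dimethyloctahydro-1-benzofuran-2-ol (anomers) | OCCC[C@H]1/C(=C(/C)CO)CC[C@]2(C)OC(O)C[C@]12C | intermediate
19 | propargyl alcohol | C#CCO | starting material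
20 | (E)-alkenylalane (dimethylaluminium alkoxide) | C[Al](C)/C=C(\C)CO[Al](C)C | intermediate
21 | (E)-3-iodo-2-methylprop-2-en-1-ol | I/C=C(\C)CO | intermediate
22 | (E)-3-iodo-2-methylprop-2-enal | I/C=C(\C)C=O | intermediate
23 | geranyl chloride, (2E)-1-chloro-3,7-dimethylocta-2,6-diene | ClC/C=C(\C)CCC=C(C)C | starting material
24 | geranylbarium chloride | Cl[Ba]C/C=C(\C)CCC=C(C)C | intermediate
25 | (1E,5E)-1-iodo-2,6,10-trimethylundeca-1,5,9-trien-3-ol (racemic) | I/C=C(\C)C(O)C/C=C(\C)CCC=C(C)C | intermediate
26 | (1E,5E)-1-iodo-2,6,10-trimethylundeca-1,5,9-trien-3-one | I/C=C(\C)C(=O)C/C=C(\C)CCC=C(C)C | intermediate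
27 | (1E,3R,5E)-1-iodo-2,6,10-trimethylundeca-1,5,9-trien-3-ol | I/C=C(\C)[C@H](O)C/C=C(\C)CCC=C(C)C | intermediate
28 | tert-butyldimethylsilyl ether of 27 | I/C=C(\C)[C@H](O[Si](C)(C)C(C)(C)C)C/C=C(\C)CCC=C(C)C | intermediate
29 | N–H hydrazone of the open hydroxy aldehyde form of 18 | OCCC[C@H]1/C(=C(/C)CO)CC[C@](C)(O)[C@]1(C)CC=NN | intermediate
30 | coupled triol (side-chain carbinol as silyl ether) | OCCC[C@H]1/C(=C(/C)CO)CC[C@](C)(O)[C@]1(C)CC/C=C(\C)[C@H](O[Si](C)(C)C(C)(C)C)C/C=C(\C)CCC=C(C)C | intermediate
31 | (Z)-enal diol (side-chain carbinol as silyl ether) | OCCC[C@H]1/C(=C(/C)C=O)CC[C@](C)(O)[C@]1(C)CC/C=C(\C)[C@H](O[Si](C)(C)C(C)(C)C)C/C=C(\C)CCC=C(C)C | intermediate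
32 | stearic acid (octadecanoic acid) | CCCCCCCCCCCCCCCCCC(=O)O | starting material
33 | silyl-protected stearate | CCCCCCCCCCCCCCCCCC(=O)OCCC[C@H]1/C(=C(/C)C=O)CC[C@](C)(O)[C@]1(C)CC/C=C(\C)[C@H](O[Si](C)(C)C(C)(C)C)C/C=C(\C)CCC=C(C)C | intermediate
34 | CNP0187319.2 | CCCCCCCCCCCCCCCCCC(=O)OCCC[C@H]1/C(=C(/C)C=O)CC[C@](C)(O)[C@]1(C)CC/C=C(\C)[C@H](O)C/C=C(\C)CCC=C(C)C | target

**Step count and risks**

Total steps: 22. Longest linear sequence: 16 steps (steps 1–12 and 19–22); the side-chain branch is steps 13–18.

Steps most likely to fail: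

1. Step 19 (proposed new method). The hydrazone may be alkenylated at nitrogen instead of carbon, or the nickel-bound carbanion equivalent may be protonated (plain Wolff–Kishner reduction to the methyl compound) or lose a β-hydride before C–C reductive elimination. The fallback sets out from 18 and returns at 30, using known chemistry. Condensation of 18 with p-toluenesulfonyl hydrazide in MeOH should give the N-tosylhydrazone F1. Transition-metal-free reductive borylation of F1 (NaH, B2pin2, toluene, 110 °C) should give the primary pinacol boronate F2. Suzuki–Miyaura coupling of F2 with 28 (Pd(dppf)Cl2, Ag2O, K2CO3, THF, 70 °C) should then give 30 with retention of the alkene geometry.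

2. Step 11. The hydride catalyst may stall at the 1,1-disubstituted enal, reduce it by hydrogen transfer, or give incomplete control of the alkene geometry. The fallback sets out from 14 and returns at 17. Epoxidation of the isopropenyl group (mCPBA, CH2Cl2) should give the epoxide F3. Meinwald rearrangement (BF3·OEt2, CH2Cl2, −78 °C) should give the α-methyl aldehyde F4. Silyl enol ether formation and bromination (TMSOTf, Et3N; then NBS) should give the α-bromo aldehyde F5. Dehydrobromination (Li2CO3, LiBr, DMF, 110 °C) should eliminate toward the ring methine and give 17, with the geometry again under the same 1,3-strain control; any (E)-isomer would be separated, re-equilibrated with catalytic pyrrolidine/AcOH and recycled.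

3. Step 5. At 140 °C the hindered [3,3] shift that builds the quaternary centre may lose out to elimination of the allylic alcohol to a diene. The fallback sets out from 6 and returns at 10. Acetylation (Ac2O, pyridine, DMAP) should give the allylic acetate F6. Ireland–Claisen rearrangement (LiN(i-Pr)2, Me3SiCl, THF, −78 °C, then 65 °C, aqueous work-up) should give the γ,δ-unsaturated acid F7 by the same suprafacial transfer at far lower temperature. Iodolactonisation of F7 (I2, NaHCO3, MeCN/H2O) should give 10 directly.

**Further compounds**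

F1 | step 19 | N-tosylhydrazone of the open form of 18 | OCCC[C@H]1/C(=C(/C)CO)CC[C@](C)(O)[C@]1(C)CC=NNS(=O)(=O)c1ccc(C)cc1
F2 | step 19 | primary pinacol boronate | OCCC[C@H]1/C(=C(/C)CO)CC[C@](C)(O)[C@]1(C)CCB1OC(C)(C)C(C)(C)O1
F3 | step 11 | epoxide of the isopropenyl group of 14 (epimers at the epoxide carbon) | CC(=O)OCCC[C@H]1[C@H](C2(C)CO2)CC[C@]3(C)OC(=O)C[C@]13C
F4 | step 11 | α-methyl aldehyde (epimers at the α-carbon) | CC(=O)OCCC[C@H]1[C@H](C(C)C=O)CC[C@]2(C)OC(=O)C[C@]12C
F5 | step 11 | α-bromo aldehyde (epimers at the α-carbon) | CC(=O)OCCC[C@H]1[C@H](C(C)(Br)C=O)CC[C@]2(C)OC(=O)C[C@]12C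
F6 | step 5 | allylic acetate of 6 | C=CC[C@H]1[C@H](C(C)=C)C[C@H](OC(C)=O)C(C)=C1C
F7 | step 5 | 2-[(1R,5R,6S)-1,2-dimethyl-5-isopropenyl-6-allylcyclohex-2-en-1-yl]acetic acid | C=CC[C@H]1[C@H](C(C)=C)CC=C(C)[C@]1(C)CC(=O)O
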